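**Retrosynthetic overview**
1. The benzofuran ring is closed last, by Sonogashira coupling and 5-endo cyclisation of an ethynyl-dihydrobenzofuran with an o-iodophenol that already carries the hydroxypropyl chain.
2. The trans-2-aryl-3-(hydroxymethyl)dihydrobenzofuran comes from a (2S)-flavanone by oxidative ring contraction (1,2-shift of ring A from C4 to C3), run in the same flask as the asymmetric conjugate arylation of a chromone that sets C2.
3. The chromone, the arylboronic acid and the iodophenol all derive from 4-bromo-2-methoxyphenol (catechol → guaiacol → bromide). The small carbon units are acetyl chloride, DMF dimethyl acetal, trimethylsilylacetylene and allyl alcohol.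
4. Ring order: pyranone ring → contracted to the dihydrofuran ring → furan ring of the benzofuran.

Assumption 1: building blocks that supply skeletal carbon are numbered as starting materials; MeI, NBS, pivaloyl chloride, B2(OH)4, HC(OMe)3 and I2 are treated as reagents.
Assumption 2: (R)-t-BuPyOx is taken to give the (2S)-flavanone (same facial sense as with carbocyclic enones, where the (S)-ligand gives the (R)-ketone); if the sense is the reverse, the (S)-ligand is used.
Target configuration: (2S,3R), trans. Ring A = benzo ring of the dihydrobenzofuran, ring B = benzo ring of the benzofuran, ring C = 4-hydroxy-3-methoxyphenyl.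

**Step 1**
Reactants: 1 catechol (benzene-1,2-diol)
Product: 2 guaiacol (2-methoxyphenol)
Conditions: MeI (1.0 equiv), Li2CO3 (1.1 equiv), DMF, 55 °C
Reagents that add atoms: iodomethane, CI
Why: Williamson mono-O-methylation; with MeI limiting, the lithium-chelated monoanion is alkylated once and the neutral product is far less nucleophilic.

**Step 2**
Reactants: 2 guaiacol
Product: 3 4-bromo-2-methoxyphenol
Conditions: NBS (1.0 equiv), MeCN, −20 → 0 °C
Reagents that add atoms: N-bromosuccinimide, O=C1CCC(=O)N1Br
Why: Electrophilic aromatic bromination; the free hydroxyl is the stronger director and sends bromine para to itself.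

**Step 3**
Reactants: 3 4-bromo-2-methoxyphenol; 4 acetyl chloride
Product: 6 1-(5-bromo-2-hydroxy-3-methoxyphenyl)ethan-1-one, via aryl acetate 5 (not isolated)
Conditions: AcCl (1.2 equiv), 25 °C; then TiCl4 (1.5 equiv), neat, 120 °C; aq. HCl work-up
Reagents that add atoms: none
Why: O-Acetylation then Fries rearrangement; the para position is blocked by bromine, so the acyl group can only move to the one free ortho position, held there as the titanium chelate of the o-hydroxy ketone.

**Step 4**
Reactants: 6 1-(5-bromo-2-hydroxy-3-methoxyphenyl)ethan-1-one; 7 N,N-dimethylformamide dimethyl acetal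
Product: 9 6-bromo-8-methoxy-4H-chromen-4-one, via enaminone 8 (not isolated)
Conditions: Me2NCH(OMe)2 (1.5 equiv), toluene, 100 °C; then conc. HCl, CH2Cl2, 40 °C
Reagents that add atoms: none
Why: Condensation of the methyl ketone with the amide acetal gives the enaminone; acid then promotes oxa-Michael addition and loss of dimethylamine to close the pyranone ring (standard chromone synthesis).

**Step 5**
Reactants: 3 4-bromo-2-methoxyphenol
Product: 10 4-bromo-2-methoxyphenyl 2,2-dimethylpropanoate
Conditions: pivaloyl chloride, Et3N, DMAP (cat.), CH2Cl2, 0 → 25 °C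
Reagents that add atoms: pivaloyl chloride, CC(C)(C)C(Cl)=O
Why: Phenol acylation; the pivalate shields ring C from the later oxidant, lowers its migratory aptitude, and is removed by LiAlH4 in step 9 without an extra step.

**Step 6**
Reactants: 10 4-bromo-2-methoxyphenyl 2,2-dimethylpropanoate
Product: 11 [4-(2,2-dimethylpropanoyloxy)-3-methoxyphenyl]boronic acid
Conditions: B2(OH)4 (1.5 equiv), Pd(OAc)2 (2 mol%), XPhos (4 mol%), KOAc (3 equiv), EtOH, 80 °C
Reagents that add atoms: tetrahydroxydiboron, OB(O)B(O)O
Why: Miyaura-type palladium-catalysed borylation gives the boronic acid directly; the hindered aryl pivalate is inert to KOAc in ethanol.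

**Step 7**
Reactants: 9 6-bromo-8-methoxy-4H-chromen-4-one; 11 [4-(2,2-dimethylpropanoyloxy)-3-methoxyphenyl]boronic acid (1.5 equiv)
Product: 14 methyl (2S,3S)-5-bromo-2-[4-(2,2-dimethylpropanoyloxy)-3-methoxyphenyl]-7-methoxy-2,3-dihydro-1-benzofuran-3-carboxylate (trans), via (S)-flavanone 12 (not isolated), via methyl enol ether 13 (not isolated)
Conditions: Pd(OCOCF3)2 (5 mol%), (R)-t-BuPyOx (6 mol%), NH4PF6 (30 mol%), H2O (5 equiv), ClCH2CH2Cl, 60 °C; then, same flask, HC(OMe)3, H2SO4, PhI(OAc)2 (1.8 equiv), 0 → 25 °C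
Reagents that add atoms: trimethyl orthoformate, COC(OC)OC; water, O
Why: Proposed new method: a one-flask enantioselective arylative ring contraction of a chromone, in which the cationic divalent-palladium/PyOx catalyst adds the aryl group of 11 to C2 of 9 (asymmetric conjugate addition, ligand control fixes C2 as S) and, without isolation, acid and HC(OMe)3 convert flavanone 12 into enol ether 13, the λ3-iodane adds to C3 anti to the C2 aryl group, ketalisation at C4 places the equatorial C3–I bond antiperiplanar to C4–C4a, and ring A shifts from C4 to C3 with inversion as iodobenzene leaves, so the ester ends trans to the aryl group (3S) while C2 is untouched; the closest known reactions are the separate palladium/PyOx conjugate arylation of chromones and the PhI(OAc)2/H2SO4/HC(OMe)3 oxidative ring contraction (1,2-aryl shift) of isolated racemic flavanones, which have not been combined into one operation on a chromone.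

**Step 8**
Reactants: 14 methyl (2S,3S)-5-bromo-2-[4-(2,2-dimethylpropanoyloxy)-3-methoxyphenyl]-7-methoxy-2,3-dihydro-1-benzofuran-3-carboxylate; 15 ethynyl(trimethyl)silane
Product: 16 methyl (2S,3S)-2-[4-(2,2-dimethylpropanoyloxy)-3-methoxyphenyl]-7-methoxy-5-[(trimethylsilyl)ethynyl]-2,3-dihydro-1-benzofuran-3-carboxylate
Conditions: PdCl2(PhCN)2 (3 mol%), [HP(t-Bu)3]BF4 (6 mol%), CuI (2 mol%), i-Pr2NH, 1,4-dioxane, 25 → 45 °C
Reagents that add atoms: none
Why: Sonogashira coupling; the bulky electron-rich phosphine lets the electron-rich aryl bromide react near room temperature, where the amine does not epimerise the C3 ester.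

**Step 9**
Reactants: 16 methyl (2S,3S)-2-[4-(2,2-dimethylpropanoyloxy)-3-methoxyphenyl]-7-methoxy-5-[(trimethylsilyl)ethynyl]-2,3-dihydro-1-benzofuran-3-carboxylate
Product: 18 4-[(2S,3R)-5-ethynyl-3-(hydroxymethyl)-7-methoxy-2,3-dihydro-1-benzofuran-2-yl]-2-methoxyphenol, via silylalkyne diol 17 (not isolated)
Conditions: LiAlH4 (4 equiv), THF, 0 °C; then MeOH, K2CO3 (cat.), 25 °C
Reagents that add atoms: none
Why: Hydride reduction of the ester to the primary alcohol with reductive removal of the pivalate, then base-catalysed methanolysis of the C–Si bond; the ester is reduced faster than it enolises, so C3 keeps its geometry (the descriptor changes from S to R only through the priority change).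

**Step 10**
Reactants: 19 prop-2-en-1-ol (allyl alcohol); 3 4-bromo-2-methoxyphenol
Product: 21 4-(3-hydroxypropyl)-2-methoxyphenol, via alkylborane 20 (not isolated)
Conditions: 9-BBN (2.2 equiv), THF, 0 → 25 °C; then 3, Pd(OAc)2 (3 mol%), SPhos (6 mol%), K3PO4, THF/H2O, 60 °C
Reagents that add atoms: none
Why: Anti-Markovnikov hydroboration (boron on the terminal carbon; the first equivalent of borane masks the hydroxyl as a borinate) followed by B-alkyl Suzuki–Miyaura coupling; the borinate is hydrolysed in the aqueous coupling medium.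

**Step 11**
Reactants: 21 4-(3-hydroxypropyl)-2-methoxyphenol
Product: 22 4-(3-hydroxypropyl)-2-iodo-6-methoxyphenol
Conditions: I2 (1.05 equiv), NaHCO3, THF/H2O, 0 → 25 °C
Reagents that add atoms: iodine, II
Why: Electrophilic iodination of the phenol; the para position is blocked, so iodine enters the only free position ortho to the hydroxyl.

**Step 12**
Reactants: 18 4-[(2S,3R)-5-ethynyl-3-(hydroxymethyl)-7-methoxy-2,3-dihydro-1-benzofuran-2-yl]-2-methoxyphenol; 22 4-(3-hydroxypropyl)-2-iodo-6-methoxyphenol
Product: 24 4-[(2S,3R)-3-(hydroxymethyl)-5-[5-(3-hydroxypropyl)-7-methoxy-1-benzofuran-2-yl]-7-methoxy-2,3-dihydro-1-benzofuran-2-yl]-2-methoxyphenol (target), via alkynylphenol 23 (not isolated)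
Conditions: PdCl2(PPh3)2 (5 mol%), CuI (10 mol%), Et3N, DMF, 60 °C, argon
Reagents that add atoms: none
Why: Sonogashira coupling followed by 5-endo-dig hydroalkoxylation of the o-alkynylphenol (Castro–Stephens/Larock-type heteroannulation) builds the 2-arylbenzofuran; free hydroxyls are tolerated and no stereocentre is touched.

**Compound list**
1 | catechol (benzene-1,2-diol) | Oc1ccccc1O | starting material
2 | guaiacol (2-methoxyphenol) | COc1ccccc1O | intermediate
3 | 4-bromo-2-methoxyphenol | COc1cc(Br)ccc1O | intermediate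
4 | acetyl chloride | CC(Cl)=O | starting material
5 | 4-bromo-2-methoxyphenyl acetate | COc1cc(Br)ccc1OC(C)=O | intermediate
6 | 1-(5-bromo-2-hydroxy-3-methoxyphenyl)ethan-1-one | CC(=O)c1cc(Br)cc(OC)c1O | intermediate
7 | N,N-dimethylformamide dimethyl acetal | COC(OC)N(C)C | starting material
8 | (E)-1-(5-bromo-2-hydroxy-3-methoxyphenyl)-3-(dimethylamino)prop-2-en-1-one | CN(C)/C=C/C(=O)c1cc(Br)cc(OC)c1O | intermediate
9 | 6-bromo-8-methoxy-4H-chromen-4-one | COc1cc(Br)cc2c(=O)ccoc12 | intermediate
10 | 4-bromo-2-methoxyphenyl 2,2-dimethylpropanoate | COc1cc(Br)ccc1OC(=O)C(C)(C)C | intermediate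
11 | [4-(2,2-dimethylpropanoyloxy)-3-methoxyphenyl]boronic acid | COc1cc(B(O)O)ccc1OC(=O)C(C)(C)C | intermediate
12 | 4-[(2S)-6-bromo-8-methoxy-4-oxo-3,4-dihydro-2H-chromen-2-yl]-2-methoxyphenyl 2,2-dimethylpropanoate | COc1cc([C@H]2Oc3c(OC)cc(Br)cc3C(=O)C2)ccc1OC(=O)C(C)(C)C | intermediate
13 | 4-[(2S)-6-bromo-4,8-dimethoxy-2H-chromen-2-yl]-2-methoxyphenyl 2,2-dimethylpropanoate | COc1cc([C@H]2Oc3c(OC)cc(Br)cc3C(OC)=C2)ccc1OC(=O)C(C)(C)C | intermediate
14 | methyl (2S,3S)-5-bromo-2-[4-(2,2-dimethylpropanoyloxy)-3-methoxyphenyl]-7-methoxy-2,3-dihydro-1-benzofuran-3-carboxylate | COc1cc([C@H]2Oc3c(OC)cc(Br)cc3[C@@H]2C(=O)OC)ccc1OC(=O)C(C)(C)C | intermediate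
15 | ethynyl(trimethyl)silane | C#C[Si](C)(C)C | starting material
16 | methyl (2S,3S)-2-[4-(2,2-dimethylpropanoyloxy)-3-methoxyphenyl]-7-methoxy-5-[(trimethylsilyl)ethynyl]-2,3-dihydro-1-benzofuran-3-carboxylate | COc1cc([C@H]2Oc3c(OC)cc(C#C[Si](C)(C)C)cc3[C@@H]2C(=O)OC)ccc1OC(=O)C(C)(C)C | intermediate
17 | 4-[(2S,3R)-3-(hydroxymethyl)-7-methoxy-5-[(trimethylsilyl)ethynyl]-2,3-dihydro-1-benzofuran-2-yl]-2-methoxyphenol | COc1cc([C@H]2Oc3c(OC)cc(C#C[Si](C)(C)C)cc3[C@@H]2CO)ccc1O | intermediate
18 | 4-[(2S,3R)-5-ethynyl-3-(hydroxymethyl)-7-methoxy-2,3-dihydro-1-benzofuran-2-yl]-2-methoxyphenol | COc1cc([C@H]2Oc3c(OC)cc(C#C)cc3[C@@H]2CO)ccc1O | intermediate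
19 | prop-2-en-1-ol (allyl alcohol) | C=CCO | starting material
20 | 9-{3-[(9-borabicyclo[3.3.1]nonan-9-yl)oxy]propyl}-9-borabicyclo[3.3.1]nonane | B1(CCCOB2C3CCCC2CCC3)C2CCCC1CCC2 | intermediate
21 | 4-(3-hydroxypropyl)-2-methoxyphenol | COc1cc(CCCO)ccc1O | intermediate
22 | 4-(3-hydroxypropyl)-2-iodo-6-methoxyphenol | COc1cc(CCCO)cc(I)c1O | intermediate
23 | 4-[(2S,3R)-5-{[2-hydroxy-5-(3-hydroxypropyl)-3-methoxyphenyl]ethynyl}-3-(hydroxymethyl)-7-methoxy-2,3-dihydro-1-benzofuran-2-yl]-2-methoxyphenol | COc1cc([C@H]2Oc3c(OC)cc(C#Cc4cc(CCCO)cc(OC)c4O)cc3[C@@H]2CO)ccc1O | intermediate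
24 | 4-[(2S,3R)-3-(hydroxymethyl)-5-[5-(3-hydroxypropyl)-7-methoxy-1-benzofuran-2-yl]-7-methoxy-2,3-dihydro-1-benzofuran-2-yl]-2-methoxyphenol | COc1cc([C@H]2Oc3c(OC)cc(-c4cc5cc(CCCO)cc(OC)c5o4)cc3[C@@H]2CO)ccc1O | target

**Total step count:** 12.
**Longest linear sequence:** 8 steps (1 → 2 → 3 → 4 → 7 → 8 → 9 → 12).

**Three steps most likely to fail**

Step 7 (the proposed new step). Risks: residual boronic acid, palladium and water from the first stage may consume or divert PhI(OAc)2; the acidic second stage may erode ee at C2; migration of ring C (isoflavone) or C3 methoxylation may compete with the ring A shift. Fallback, known chemistry, two separate reactions in place of the one-flask process: it sets out from 9 and 11. The conjugate addition is run alone under the same divalent-palladium/PyOx conditions, and (S)-flavanone 12 is isolated and recrystallised to raise its ee. Purified 12 is then ring-contracted with PhI(OAc)2/H2SO4 in HC(OMe)3, the documented conversion of flavanones into trans methyl 2-aryl-2,3-dihydrobenzofuran-3-carboxylates. The route is rejoined at 14; this fallback makes no compound that is missing from the list (F0).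

Step 3. Risks: TiCl4 at 120 °C may cleave the methoxy group next to the chelating oxygen, or the Fries rearrangement of the deactivated bromoarene may stall at acetate 5. Fallback, ortho-formylation and carbonyl addition in place of acyl migration: it sets out from 3. Magnesium-directed ortho-formylation (MgCl2, Et3N, paraformaldehyde, MeCN, reflux) gives 5-bromo-2-hydroxy-3-methoxybenzaldehyde F1. MeMgBr (2.5 equiv, THF, 0 °C) adds to give 4-bromo-2-(1-hydroxyethyl)-6-methoxyphenol F2. Benzylic oxidation with MnO2 in CH2Cl2 returns the route at ketone 6.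

Step 12. Risks: oxidative homocoupling of alkyne 18, incomplete cyclisation of 23, and base sensitivity of the p-hydroxybenzyl aryl ether of 18 at 60 °C. Fallback, benzofuran built first on ring B and joined by C–H arylation: it sets out from 22 and 14 (steps 8 and 9 are skipped). Iodophenol 22 and silane 15 under PdCl2(PPh3)2/CuI/Et3N at 60 °C give 3-[7-methoxy-2-(trimethylsilyl)-1-benzofuran-5-yl]propan-1-ol F3. n-Bu4NF completes any unfinished cyclisation and removes silicon to give 3-(7-methoxy-1-benzofuran-5-yl)propan-1-ol F4. Direct C2–H arylation of F4 with bromide 14 (Pd(OAc)2, [HPCy3]BF4, pivalic acid, K2CO3, DMA, 100 °C) gives methyl (2S,3S)-2-[4-(2,2-dimethylpropanoyloxy)-3-methoxyphenyl]-5-[5-(3-hydroxypropyl)-7-methoxy-1-benzofuran-2-yl]-7-methoxy-2,3-dihydro-1-benzofuran-3-carboxylate F5. LiAlH4 (THF, 0 °C) then reduces the ester and removes the pivalate, returning the route at target 24.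

**Further compounds**
F1 | step 3 | 5-bromo-2-hydroxy-3-methoxybenzaldehyde | COc1cc(Br)cc(C=O)c1O
F2 | step 3 | 4-bromo-2-(1-hydroxyethyl)-6-methoxyphenol (racemic) | CC(O)c1cc(Br)cc(OC)c1O
F0 | step 7 | none | none
F3 | step 12 | 3-[7-methoxy-2-(trimethylsilyl)-1-benzofuran-5-yl]propan-1-ol | COc1cc(CCCO)cc2cc([Si](C)(C)C)oc12
F4 | step 12 | 3-(7-methoxy-1-benzofuran-5-yl)propan-1-ol | COc1cc(CCCO)cc2ccoc12
F5 | step 12 | methyl (2S,3S)-2-[4-(2,2-dimethylpropanoyloxy)-3-methoxyphenyl]-5-[5-(3-hydroxypropyl)-7-methoxy-1-benzofuran-2-yl]-7-methoxy-2,3-dihydro-1-benzofuran-3-carboxylate | COc1cc([C@H]2Oc3c(OC)cc(-c4cc5cc(CCCO)cc(OC)c5o4)cc3[C@@H]2C(=O)OC)ccc1OC(=O)C(C)(C)C
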